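**Retrosynthetic overview**

1. The (Z)-feruloyl ester on O19 comes from a Still–Gennari olefination on the C19 phosphonoacetate; the C13(16),C14 diene from a C13 methyl ketone (enol triflate, Stille coupling); 8α-OH and C19-OH from one LiAlH4 reduction of an 8α,17-epoxy 19-ester.
2. C4 (4α-CH3, 4β-C19) is set by dissolving-metal reductive methylation of a Δ3-19-ester; the same operation removes a 1,3-dithiane from C1.
3. Rings A and B are formed together from an acyclic triene by an intramolecular Diels–Alder reaction with inverse electron demand: diene C2=C3–C4(CO2Me)=C5, dienophile C1=C10 (ketene dithioacetal), tether C6–C9. Ring B closes through C5–C10, ring A through C1–C2.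
4. Enabling feature: ring A (C1–C5, C10) holds the two new bonds on either side of the C2–C5 unit, so a temporary C3=C4 double bond (C19 at the ester level on C4) makes it the cyclohexene of a [4+2] addition, with C6–C9 of ring B as tether. The dithiane on C1 makes C1=C10 electron-rich and, by 1,3-allylic strain against C9, controls C5, C10 and their relation to C9.
5. The triene comes from (R)-limonene, whose ten carbons become C1, C7–C13, C16 and C17 (C9 is limonene C4): allylic lithiation/oxirane opening adds C5–C6, cleavage of the ring alkene frees C1 and C13.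

Key step: step 12

Remark: atom labels C1–C20 and the descriptors α/β follow the labdane numbering of the target (the methyl on C10 is β). Three short-lived stereocentres (oxirane, diol, C10 of the α-methyl ester) are carried as diastereomer mixtures because later steps erase them.

**Route**

Step 1
Reactants: 1 (R)-(+)-limonene; 2 oxirane
Product: 3 4-[(1R)-4-methylcyclohex-3-en-1-yl]pent-4-en-1-ol
Conditions: n-BuLi, TMEDA, hexane, 23 °C; then oxirane, THF, −78 to 0 °C; H2O
Reagents that add atoms: oxirane 2, C1CO1
Why: Allylic lithiation of limonene at the isopropenyl methyl group gives a 2-substituted allyllithium with two equivalent termini, which opens the epoxide (SN2 epoxide alkylation); the stereocentre (later C9) comes from the chiral pool and is not touched.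

Step 2
Reactants: 3; 4 3-chloroperoxybenzoic acid (mCPBA)
Product: 5 4-[(4R)-1-methyl-7-oxabicyclo[4.1.0]heptan-4-yl]pent-4-en-1-ol (both oxirane diastereomers)
Conditions: mCPBA (1.0 equiv), NaHCO3, CH2Cl2, 0 °C
Reagents that add atoms: mCPBA 4, OOC(=O)c1cccc(Cl)c1
Why: Prilezhaev epoxidation should take the more electron-rich trisubstituted ring alkene in preference to the 1,1-disubstituted one; the two oxirane centres need no control because both carbons become carbonyl groups in step 3.

Step 3
Reactants: 5; 6 water
Product: 8 (3R)-3-(5-hydroxypent-1-en-2-yl)-6-oxoheptanal, via 1,2-diol 7 (not isolated)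
Conditions: H5IO6, THF/H2O, 0 to 23 °C
Reagents that add atoms: water 6, O
Why: Acid-assisted epoxide hydrolysis and Malaprade glycol cleavage in one pot open the limonene ring to the keto aldehyde; no stereocentre is formed and C9, β to both carbonyl groups, cannot epimerise.

Step 4
Reactants: 8; 9 sodium chlorite
Product: 10 (3R)-3-(5-hydroxypent-1-en-2-yl)-6-oxoheptanoic acid
Conditions: NaClO2, NaH2PO4, 2-methylbut-2-ene, t-BuOH/H2O, 0 to 23 °C
Reagents that add atoms: sodium chlorite 9, [Na+].[O-]Cl=O
Why: Pinnick oxidation converts the aldehyde into the acid and leaves the ketone, the primary alcohol and the alkene alone, since the hypochlorite formed is trapped by the scavenger alkene.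

Step 5
Reactants: 10; 11 iodomethane
Product: 12 methyl (3R)-3-(5-hydroxypent-1-en-2-yl)-6-oxoheptanoate
Conditions: K2CO3, MeI, DMF, 23 °C
Reagents that add atoms: iodomethane 11, CI
Why: SN2 O-alkylation of the carboxylate gives the methyl ester; this weak base does not alkylate the alcohol or enolise the ketone.

Step 6
Reactants: 12; 13 ethane-1,2-diol
Product: 14 methyl (3R)-3-(5-hydroxypent-1-en-2-yl)-5-(2-methyl-1,3-dioxolan-2-yl)pentanoate
Conditions: ethane-1,2-diol, PPTS (cat.), benzene, reflux, Dean–Stark trap
Reagents that add atoms: ethane-1,2-diol 13, OCCO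
Why: Acid-catalysed ketalisation masks the methyl ketone (later C13) as a dioxolane that should survive enolate, organoaluminium and dissolving-metal conditions.

Step 7
Reactants: 14; 11 iodomethane
Product: 15 methyl (2RS,3R)-3-(5-hydroxypent-1-en-2-yl)-2-methyl-5-(2-methyl-1,3-dioxolan-2-yl)pentanoate
Conditions: LiN(i-Pr)2 (2.1 equiv), THF, −78 °C; MeI (1.05 equiv), −78 to −40 °C
Reagents that add atoms: iodomethane 11, CI
Why: Ester enolate alkylation introduces C20 (the lithium alkoxide formed alongside should not be methylated at this temperature); the new centre at C10 is left as a mixture because it becomes sp2 in step 8.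

Step 8
Reactants: 15; 16 propane-1,3-dithiol
Product: 17 (5S)-6-(1,3-dithian-2-ylidene)-4-methylidene-5-[2-(2-methyl-1,3-dioxolan-2-yl)ethyl]heptan-1-ol
Conditions: AlMe3 (4.5 equiv), propane-1,3-dithiol (2.2 equiv), CH2Cl2, 0 to 23 °C; then 15, 23 to 40 °C
Reagents that add atoms: propane-1,3-dithiol 16, SCCCS
Why: Bis(dimethylaluminium) propane-1,3-dithiolate converts an ester bearing an α-hydrogen into the ketene dithioacetal (thioester formation, second Al–S addition, loss of the aluminium-bound oxygen), which makes C1=C10 an electron-rich alkene; no stereocentre is formed and both C10 epimers converge.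

Step 9
Reactants: 17
Product: 18 (5S)-6-(1,3-dithian-2-ylidene)-4-methylidene-5-[2-(2-methyl-1,3-dioxolan-2-yl)ethyl]heptanal
Conditions: SO3·pyridine, DMSO, i-Pr2NEt, CH2Cl2, 0 °C
Reagents that add atoms: none
Why: Parikh–Doering oxidation is chosen because activated DMSO should oxidise the primary alcohol without oxidising sulfur or hydrolysing the ketene dithioacetal.

Step 10
Reactants: 18; 19 methyl bromo[bis(2,2,2-trifluoroethoxy)phosphoryl]acetate
Product: 20 methyl (2E,7S)-2-bromo-8-(1,3-dithian-2-ylidene)-6-methylidene-7-[2-(2-methyl-1,3-dioxolan-2-yl)ethyl]non-2-enoate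
Conditions: KOt-Bu, 18-crown-6, THF, −78 °C
Reagents that add atoms: methyl bromo[bis(2,2,2-trifluoroethoxy)phosphoryl]acetate 19, COC(=O)C(Br)P(=O)(OCC(F)(F)F)OCC(F)(F)F
Why: Horner–Wadsworth–Emmons olefination with the trifluoroethyl bromophosphonoacetate (Still–Gennari-type kinetic control) should place C6 cis to the ester, giving the (E)-α-bromo enoate needed for an outward-pointing tether on the later diene.

Step 11
Reactants: 20; 21 tributyl(vinyl)stannane
Product: 22 methyl (2Z,7S)-8-(1,3-dithian-2-ylidene)-2-ethenyl-6-methylidene-7-[2-(2-methyl-1,3-dioxolan-2-yl)ethyl]non-2-enoate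
Conditions: Pd2(dba)3 (cat.), AsPh3, CuI, NMP, 23 °C
Reagents that add atoms: tributyl(vinyl)stannane 21, C=C[Sn](CCCC)(CCCC)CCCC
Why: Stille coupling of the alkenyl bromide proceeds with retention of double-bond geometry and builds the 2-(methoxycarbonyl)-1,3-diene at room temperature, below the onset of cycloaddition; the triene is used at once.

Step 12
Reactants: 22
Product: 23 methyl 13,13-(ethylenedioxy)-1,1-(propane-1,3-diyldisulfanediyl)-14,15,18-trinorlabda-3,8(17)-dien-19-oate (5α-H, 9α-H, 10β-CH3)
Conditions: toluene (0.005 M), BHT, K2CO3 (solid), 120 °C, sealed tube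
Reagents that add atoms: none
Why: This is an intramolecular Diels–Alder reaction with inverse electron demand: the HOMO of the ketene dithioacetal (large coefficient on C10) meets the LUMO of the 2-(methoxycarbonyl)diene (large coefficient on C5), so C5–C10 bonding should run ahead of C1–C2 bonding in a concerted, asynchronous [4+2] step whose tether-enforced regiochemistry is also the electronically preferred one. The closest known reaction types are the cycloadditions of 2-acceptor-substituted 1,3-dienes with enol ethers, vinyl sulfides and ketene acetals, and the thermal cyclisation of 1,7,9-decatrienes to octalins. Ring B closes through C5–C10 over the four-atom tether C6–C9 in a chair-like array, and ring A closes as the cyclohexene (C3=C4) of the cycloaddition itself. For C10 and C5, 1,3-allylic strain between the sulfur cis to C9 and the substituents on C9 should hold H9 in the plane of C1=C10 with C8 anti, which places C1 equatorial on the forming ring B; the ester cis to C6 holds C7 anti to C4 in the same way, so both π-units are equatorial and the ring fusion should be trans (5α-H, 10β-CH3). The same strain element makes the tether deliver the diene to the face of C10 anti to C11, so C11 becomes equatorial (9α-H), and the stereocentre from limonene thereby fixes the absolute configuration of C5 and C10. The step needs chemoselectivity (the 8(17)-methylene is only two atoms from the diene and cannot reach it, and the ester carbonyl is a poor heterodiene), regioselectivity (given by tether and polarity) and diastereoselectivity (given by the two allylic-strain elements).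

Step 13
Reactants: 23; 11 iodomethane; 6 water
Product: 25 methyl 13-oxo-14,15-dinorlabd-8(17)-en-19-oate, via ketal ester 24 (not isolated)
Conditions: Li, NH3(l)/THF, t-BuOH (1 equiv), −78 to −33 °C; MeI, −78 °C; then 1 M HCl, THF, 23 °C
Reagents that add atoms: iodomethane 11, CI; water 6, O
Why: Dissolving-metal reduction turns the enoate into the C4 ester enolate and cleaves both C–S bonds of the dithiane (Birch-type reductive alkylation combined with thioketal desulfurisation); MeI should then alkylate the enolate from the α-face, anti to the axial C10 methyl, setting 4α-CH3/4β-CO2Me, and the acidic work-up hydrolyses the dioxolane.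

Step 14
Reactants: 25; 4 mCPBA
Product: 26 methyl 8α,17-epoxy-13-oxo-14,15-dinorlabdan-19-oate
Conditions: mCPBA, NaHCO3, CH2Cl2, 0 °C
Reagents that add atoms: mCPBA 4, OOC(=O)c1cccc(Cl)c1
Why: Prilezhaev epoxidation of the exocyclic alkene should occur from the α-face, the β-face being screened by the axial C10 methyl, which sets the C8–O bond α; the ketone is inert to buffered peracid at this temperature.

Step 15
Reactants: 26; 27 N-phenylbis(trifluoromethanesulfonimide)
Product: 28 methyl 8α,17-epoxy-13-[(trifluoromethanesulfonyl)oxy]-14,15-dinorlabd-13(16)-en-19-oate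
Conditions: LiN(i-Pr)2, THF, −78 °C; PhNTf2, −78 to 0 °C
Reagents that add atoms: N-phenylbis(trifluoromethanesulfonimide) 27, FC(F)(F)S(=O)(=O)N(c1ccccc1)S(=O)(=O)C(F)(F)F
Why: Kinetic deprotonation of the methyl ketone at the methyl group and O-sulfonylation give the terminal enol triflate; the quaternary ester has no α-hydrogen and the epoxide should tolerate the amide base at low temperature.

Step 16
Reactants: 28; 21 tributyl(vinyl)stannane
Product: 29 methyl 8α,17-epoxylabda-13(16),14-dien-19-oate
Conditions: Pd2(dba)3 (cat.), AsPh3, NMP, 23 °C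
Reagents that add atoms: tributyl(vinyl)stannane 21, C=C[Sn](CCCC)(CCCC)CCCC
Why: Stille coupling of the enol triflate installs C14–C15 and completes the 2-substituted buta-1,3-diene under neutral, halide-free conditions that should leave the epoxide alone.

Step 17
Reactants: 29
Product: 30 labda-13(16),14-diene-8α,19-diol
Conditions: LiAlH4, THF, 0 to 23 °C
Reagents that add atoms: none
Why: Hydride reduction converts the axial ester into the C19 primary alcohol and opens the epoxide at the unhindered C17 methylene, leaving the tertiary 8α-alcohol with its C8–O bond unchanged; the conjugated diene is not reduced.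

Step 18
Reactants: 30; 31 [bis(2,2,2-trifluoroethoxy)phosphoryl]acetic acid
Product: 32 8α-hydroxylabda-13(16),14-dien-19-yl [bis(2,2,2-trifluoroethoxy)phosphoryl]acetate
Conditions: DCC, DMAP (cat.), CH2Cl2, 0 to 23 °C
Reagents that add atoms: [bis(2,2,2-trifluoroethoxy)phosphoryl]acetic acid 31, OC(=O)CP(=O)(OCC(F)(F)F)OCC(F)(F)F
Why: Steglich esterification should acylate the primary neopentyl alcohol and leave the tertiary 8α-alcohol free.

Step 19
Reactants: 32; 33 4-formyl-2-methoxyphenyl acetate
Product: 35 8α-hydroxylabda-13(16),14-dien-19-yl (2Z)-3-(4-hydroxy-3-methoxyphenyl)prop-2-enoate, via aryl acetate 34 (not isolated)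
Conditions: KN(SiMe3)2 (1.0 equiv), 18-crown-6, THF, −78 °C; then pyrrolidine, 0 °C; exclusion of light
Reagents that add atoms: 4-formyl-2-methoxyphenyl acetate 33, CC(=O)Oc1ccc(C=O)cc1OC
Why: Still–Gennari olefination of the aromatic aldehyde should give the (Z)-cinnamate under kinetic control, and aminolysis of the aryl acetate by pyrrolidine frees the phenol without a strongly basic step that could isomerise the Z-alkene or cleave the cinnamate.

**Compound list**

1 | (R)-(+)-limonene, (4R)-1-methyl-4-(prop-1-en-2-yl)cyclohex-1-ene | CC1=CC[C@@H](CC1)C(C)=C | starting material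
2 | oxirane | C1CO1 | starting material
3 | 4-[(1R)-4-methylcyclohex-3-en-1-yl]pent-4-en-1-ol | CC1=CC[C@@H](CC1)C(=C)CCCO | intermediate
4 | 3-chloroperoxybenzoic acid (mCPBA) | OOC(=O)c1cccc(Cl)c1 | starting material
5 | 4-[(4R)-1-methyl-7-oxabicyclo[4.1.0]heptan-4-yl]pent-4-en-1-ol (both oxirane diastereomers) | CC12OC1C[C@@H](CC2)C(=C)CCCO | intermediate
6 | water | O | starting material
7 | (4R)-4-(5-hydroxypent-1-en-2-yl)-1-methylcyclohexane-1,2-diol (diastereomers at C1 and C2; not isolated) | CC1(O)C(O)C[C@@H](CC1)C(=C)CCCO | intermediate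
8 | (3R)-3-(5-hydroxypent-1-en-2-yl)-6-oxoheptanal | CC(=O)CC[C@@H](C(=C)CCCO)CC=O | intermediate
9 | sodium chlorite | [Na+].[O-]Cl=O | starting material
10 | (3R)-3-(5-hydroxypent-1-en-2-yl)-6-oxoheptanoic acid | CC(=O)CC[C@@H](C(=C)CCCO)CC(=O)O | intermediate
11 | iodomethane | CI | starting material
12 | methyl (3R)-3-(5-hydroxypent-1-en-2-yl)-6-oxoheptanoate | CC(=O)CC[C@@H](C(=C)CCCO)CC(=O)OC | intermediate
13 | ethane-1,2-diol | OCCO | starting material
14 | methyl (3R)-3-(5-hydroxypent-1-en-2-yl)-5-(2-methyl-1,3-dioxolan-2-yl)pentanoate | CC1(OCCO1)CC[C@@H](C(=C)CCCO)CC(=O)OC | intermediate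
15 | methyl (2RS,3R)-3-(5-hydroxypent-1-en-2-yl)-2-methyl-5-(2-methyl-1,3-dioxolan-2-yl)pentanoate (C2 epimers) | CC1(OCCO1)CC[C@@H](C(=C)CCCO)C(C)C(=O)OC | intermediate
16 | propane-1,3-dithiol | SCCCS | starting material
17 | (5S)-6-(1,3-dithian-2-ylidene)-4-methylidene-5-[2-(2-methyl-1,3-dioxolan-2-yl)ethyl]heptan-1-ol | CC1(OCCO1)CC[C@@H](C(=C)CCCO)C(C)=C1SCCCS1 | intermediate
18 | (5S)-6-(1,3-dithian-2-ylidene)-4-methylidene-5-[2-(2-methyl-1,3-dioxolan-2-yl)ethyl]heptanal | CC1(OCCO1)CC[C@@H](C(=C)CCC=O)C(C)=C1SCCCS1 | intermediate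
19 | methyl bromo[bis(2,2,2-trifluoroethoxy)phosphoryl]acetate | COC(=O)C(Br)P(=O)(OCC(F)(F)F)OCC(F)(F)F | starting material
20 | methyl (2E,7S)-2-bromo-8-(1,3-dithian-2-ylidene)-6-methylidene-7-[2-(2-methyl-1,3-dioxolan-2-yl)ethyl]non-2-enoate | CC1(OCCO1)CC[C@@H](C(=C)CC/C=C(/Br)C(=O)OC)C(C)=C1SCCCS1 | intermediate
21 | tributyl(vinyl)stannane | C=C[Sn](CCCC)(CCCC)CCCC | starting material
22 | methyl (2Z,7S)-8-(1,3-dithian-2-ylidene)-2-ethenyl-6-methylidene-7-[2-(2-methyl-1,3-dioxolan-2-yl)ethyl]non-2-enoate | CC1(OCCO1)CC[C@@H](C(=C)CC/C=C(/C=C)C(=O)OC)C(C)=C1SCCCS1 | intermediate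
23 | methyl 13,13-(ethylenedioxy)-1,1-(propane-1,3-diyldisulfanediyl)-14,15,18-trinorlabda-3,8(17)-dien-19-oate (5α-H, 9α-H, 10β-CH3) | CC1(OCCO1)CC[C@@H]1[C@@]2(C)C3(SCCCS3)CC=C(C(=O)OC)[C@@H]2CCC1=C | intermediate
24 | methyl 13,13-(ethylenedioxy)-14,15-dinorlabd-8(17)-en-19-oate (4α-CH3, 4β-CO2Me; not isolated) | CC1(OCCO1)CC[C@@H]1[C@@]2(C)CCC[C@](C)(C(=O)OC)[C@@H]2CCC1=C | intermediate
25 | methyl 13-oxo-14,15-dinorlabd-8(17)-en-19-oate | CC(=O)CC[C@@H]1[C@@]2(C)CCC[C@](C)(C(=O)OC)[C@@H]2CCC1=C | intermediate
26 | methyl 8α,17-epoxy-13-oxo-14,15-dinorlabdan-19-oate | CC(=O)CC[C@@H]1[C@@]2(C)CCC[C@](C)(C(=O)OC)[C@@H]2CC[C@@]1(C3)O3 | intermediate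
27 | N-phenylbis(trifluoromethanesulfonimide) | FC(F)(F)S(=O)(=O)N(c1ccccc1)S(=O)(=O)C(F)(F)F | starting material
28 | methyl 8α,17-epoxy-13-[(trifluoromethanesulfonyl)oxy]-14,15-dinorlabd-13(16)-en-19-oate | C=C(OS(=O)(=O)C(F)(F)F)CC[C@@H]1[C@@]2(C)CCC[C@](C)(C(=O)OC)[C@@H]2CC[C@@]1(C3)O3 | intermediate
29 | methyl 8α,17-epoxylabda-13(16),14-dien-19-oate | C=CC(=C)CC[C@@H]1[C@@]2(C)CCC[C@](C)(C(=O)OC)[C@@H]2CC[C@@]1(C3)O3 | intermediate
30 | labda-13(16),14-diene-8α,19-diol | C=CC(=C)CC[C@@H]1[C@@]2(C)CCC[C@](C)(CO)[C@@H]2CC[C@@]1(C)O | intermediate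
31 | [bis(2,2,2-trifluoroethoxy)phosphoryl]acetic acid | OC(=O)CP(=O)(OCC(F)(F)F)OCC(F)(F)F | starting material
32 | 8α-hydroxylabda-13(16),14-dien-19-yl [bis(2,2,2-trifluoroethoxy)phosphoryl]acetate | C=CC(=C)CC[C@@H]1[C@@]2(C)CCC[C@](C)(COC(=O)CP(=O)(OCC(F)(F)F)OCC(F)(F)F)[C@@H]2CC[C@@]1(C)O | intermediate
33 | 4-formyl-2-methoxyphenyl acetate (vanillin acetate) | CC(=O)Oc1ccc(C=O)cc1OC | starting material
34 | 8α-hydroxylabda-13(16),14-dien-19-yl (2Z)-3-(4-acetoxy-3-methoxyphenyl)prop-2-enoate (not isolated) | C=CC(=C)CC[C@@H]1[C@@]2(C)CCC[C@](C)(COC(=O)/C=C\c3ccc(OC(C)=O)c(OC)c3)[C@@H]2CC[C@@]1(C)O | intermediate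
35 | 8α-hydroxylabda-13(16),14-dien-19-yl (2Z)-3-(4-hydroxy-3-methoxyphenyl)prop-2-enoate (CNP0142252.2) | C=CC(=C)CC[C@@H]1[C@@]2(C)CCC[C@](C)(COC(=O)/C=C\c3ccc(O)c(OC)c3)[C@@H]2CC[C@@]1(C)O | target

**Step count and risks**

Total step count: 19. Longest linear sequence: 19 steps (steps 1 to 19 from (R)-limonene 1; every other component is a commercial reagent).

Steps most likely to fail:

1. Step 12. The fully substituted ketene dithioacetal may add too slowly, so that bimolecular dimerisation of the 2-(methoxycarbonyl)diene or protonolysis of the ketene dithioacetal outruns ring closure; a late, loose transition state could also lose part of the allylic-strain control. The fallback replaces the thermal cycloaddition by a chelate-activated, stepwise ionic annulation at low temperature. It sets out from 22: LiOH in THF/H2O gives the dienoic acid F1, which is converted through its pivaloyl mixed anhydride and lithiated 1,3-oxazolidin-2-one into the N-acyl oxazolidinone F2. Me2AlCl in CH2Cl2 at −78 °C should then bind the imide as a chelate and trigger conjugate addition of C10 to C5 (Mukaiyama–Michael manifold), followed by capture of the 1,3-dithian-2-ylium ion at C1 by C2 of the aluminium dienolate, giving the bicyclic imide F3. NaOMe in MeOH at 0 °C returns the route at 23.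

2. Step 8. Thiolate transfer to the hindered α-branched ester may stop at the thioester stage, and the Lewis-acidic aluminium reagent may exchange the dioxolane for a second dithiane. The fallback brings sulfur in stepwise and closes the dithiane ring by S-alkylation under basic conditions. It sets out from 15: Me2AlS(CH2)3Cl (from AlMe3 and 3-chloropropane-1-thiol, 23 °C) gives the S-(3-chloropropyl) thioester F4, and Lawesson's reagent in toluene at 80 °C gives the dithioester F5. LiN(i-Pr)2 in THF then forms the ene-thiolate, which closes the 1,3-dithiane ring by intramolecular S-alkylation and returns the route at 17.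

3. Step 13. Three reductive events share one pot: cleavage of the second C–S bond may lag behind (leaving a 3-sulfanylpropyl sulfide), the ester may be over-reduced, and the enolate may be quenched by proton transfer before it is alkylated. The fallback separates the events and uses radical and hydride chemistry instead of dissolving metal. It sets out from 23: Bu3SnH and AIBN in toluene at 110 °C remove the dithiane to give the dienoate F6. Conjugate reduction with KBH(s-Bu)3 in THF at −78 °C and trapping of the potassium enolate with MeI give 24, which 1 M HCl hydrolyses to 25, where the route is rejoined.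

Further compounds

F1 | step 12 | (2Z,7S)-8-(1,3-dithian-2-ylidene)-2-ethenyl-6-methylidene-7-[2-(2-methyl-1,3-dioxolan-2-yl)ethyl]non-2-enoic acid | CC1(OCCO1)CC[C@@H](C(=C)CC/C=C(/C=C)C(=O)O)C(C)=C1SCCCS1
F2 | step 12 | 3-[(2Z,7S)-8-(1,3-dithian-2-ylidene)-2-ethenyl-6-methylidene-7-[2-(2-methyl-1,3-dioxolan-2-yl)ethyl]non-2-enoyl]-1,3-oxazolidin-2-one | CC1(OCCO1)CC[C@@H](C(=C)CC/C=C(/C=C)C(=O)N1CCOC1=O)C(C)=C1SCCCS1
F3 | step 12 | 3-[13,13-(ethylenedioxy)-1,1-(propane-1,3-diyldisulfanediyl)-14,15,18-trinorlabda-3,8(17)-dien-19-oyl]-1,3-oxazolidin-2-one | CC1(OCCO1)CC[C@@H]1[C@@]2(C)C3(SCCCS3)CC=C(C(=O)N3CCOC3=O)[C@@H]2CCC1=C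
F4 | step 8 | S-(3-chloropropyl) (2RS,3R)-3-(5-hydroxypent-1-en-2-yl)-2-methyl-5-(2-methyl-1,3-dioxolan-2-yl)pentanethioate | CC1(OCCO1)CC[C@@H](C(=C)CCCO)C(C)C(=O)SCCCCl
F5 | step 8 | 3-chloropropyl (2RS,3R)-3-(5-hydroxypent-1-en-2-yl)-2-methyl-5-(2-methyl-1,3-dioxolan-2-yl)pentanedithioate | CC1(OCCO1)CC[C@@H](C(=C)CCCO)C(C)C(=S)SCCCCl
F6 | step 13 | methyl 13,13-(ethylenedioxy)-14,15,18-trinorlabda-3,8(17)-dien-19-oate | CC1(OCCO1)CC[C@@H]1[C@@]2(C)CCC=C(C(=O)OC)[C@@H]2CCC1=C
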